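**Assumption:** Stevensine has no stereocentres (the only C=C is in the ring and the molecule is achiral), so "single enantiomer" does not apply. The two stereo-relevant intermediates (the carbinol in step 5) are racemic and are destroyed in step 6. The final product is isolated as its HCl salt and free-based if needed.

## Retrosynthesis
- The 2-aminoimidazole is built last, from an α-bromo methyl ketone and acetylguanidine, on the acetyl group of enone **9**.
- Enone **9** comes from ethynyl carbinol **8** by Rupe rearrangement. Carbinol **8** comes from dibromo-dione **6** by ethynyl Grignard addition.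
- Dione **6** comes from bromination of the pyrrolo-azepinedione **5**. The seven-membered ring of **5** is closed by intramolecular Friedel–Crafts acylation of pyrrole C3 with the acid of **4**.
- Order of ring formation: pyrrole (commercial), then azepinone (step 3), then imidazole (step 8).

## Route

**Step 1**
Reactants: **1** 2-(trichloroacetyl)-1H-pyrrole; **2** methyl 3-aminopropanoate hydrochloride
Product: **3** methyl 3-(1H-pyrrole-2-carboxamido)propanoate
Conditions: Et3N, MeCN, rt
Reagents that add atoms: none (CCl3 leaves as CHCl3)
Why: The amine displaces CCl3⁻ from the trichloromethyl ketone (haloform-type acyl transfer) to give the amide cleanly. No stereocentre is formed.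

**Step 2**
Reactant: **3**
Product: **4** 3-(1H-pyrrole-2-carboxamido)propanoic acid
Conditions: LiOH, THF/H2O, rt; then 1 M HCl
Reagents that add atoms: none
Why: Saponification of the methyl ester leaves the pyrrole amide intact and frees the acid needed for acylation.

**Step 3**
Reactant: **4**
Product: **5** 1,5,6,7-tetrahydropyrrolo[2,3-c]azepine-4,8-dione
Conditions: PPA, 90 °C
Reagents that add atoms: none
Why: The carboxylic acid, activated as a mixed phosphoric anhydride, acylates pyrrole C3 in an intramolecular Friedel–Crafts acylation. The tether only reaches C3, so the seven-membered ring forms regiospecifically.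

**Step 4**
Reactant: **5**
Product: **6** 2,3-dibromo-1,5,6,7-tetrahydropyrrolo[2,3-c]azepine-4,8-dione
Conditions: NBS (2.2 equiv), THF, 0 °C to rt
Reagents that add atoms: NBS, O=C1CCC(=O)N1Br
Why: Electrophilic aromatic bromination of the only two free pyrrole CH positions (C2 and C3 in azepine numbering, i.e. pyrrole C5 and C4) installs the dibromopyrrole. Pyrrole bromination is much faster than ketone α-bromination.

**Step 5**
Reactants: **6**; **7** ethynylmagnesium bromide
Product: **8** 2,3-dibromo-4-ethynyl-4-hydroxy-1,5,6,7-tetrahydropyrrolo[2,3-c]azepin-8-one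
Conditions: **7** (5 equiv), CeCl3, THF, 0 °C to rt
Reagents that add atoms: **7**, C#C[Mg]Br
Why: The first two equivalents deprotonate the pyrrole and lactam NH; the excess acetylide adds to the ketone (Grignard/Ce-mediated 1,2-addition). This creates a racemic tertiary carbinol, which is destroyed in step 6.

**Step 6**
Reactant: **8**
Product: **9** 4-acetyl-2,3-dibromo-1,6-dihydropyrrolo[2,3-c]azepin-8(7H)-one
Conditions: HCO2H, 90 °C
Reagents that add atoms: none (net isomerization)
Why: Rupe rearrangement. Acid dehydrates the tertiary carbinol toward C5 to give an enyne, whose alkyne is then hydrated in a Markovnikov sense to the methyl ketone. This sets the endocyclic C4=C5 bond conjugated with the pyrrole, and the CH2–NH unit is retained.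

**Step 7**
Reactant: **9**
Product: **10** 4-(bromoacetyl)-2,3-dibromo-1,6-dihydropyrrolo[2,3-c]azepin-8(7H)-one
Conditions: CuBr2 (2 equiv), EtOAc/CHCl3, reflux
Reagents that add atoms: CuBr2, [Cu+2].[Br-].[Br-]
Why: CuBr2 α-brominates the methyl ketone selectively (via the enol) without adding to the enone C=C. The pyrrole has no free CH left to brominate.

**Step 8**
Reactants: **10**; **11** N-acetylguanidine
Product: **12** N-[5-(2,3-dibromo-8-oxo-1,6,7,8-tetrahydropyrrolo[2,3-c]azepin-4-yl)-1H-imidazol-2-yl]acetamide
Conditions: **11** (3 equiv), DMF, rt, then 60 °C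
Reagents that add atoms: **11**, CC(=O)NC(N)=N
Why: Hantzsch-type 2-aminoimidazole synthesis. One guanidine N alkylates the CH2Br (losing HBr), and the other N condenses onto the ketone (losing H2O) to aromatize to the imidazole. The acetyl group prevents over-alkylation. No stereocentre is formed.

**Step 9**
Reactant: **12**
Product: **13** stevensine
Conditions: 3 M HCl, MeOH/H2O, 70 °C
Reagents that add atoms: none (water hydrolyses the acetamide and leaves as AcOH)
Why: Acid hydrolysis of the 2-acetamido group. The conjugated pyrrole lactam, the C=C and the aryl C–Br bonds survive.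

## Compound list
| No. | Name | SMILES | Role |
|---|---|---|---|
| 1 | 2-(trichloroacetyl)-1H-pyrrole | O=C(C(Cl)(Cl)Cl)c1ccc[nH]1 | starting material |
| 2 | methyl 3-aminopropanoate hydrochloride | COC(=O)CCN.Cl | starting material |
| 3 | methyl 3-(1H-pyrrole-2-carboxamido)propanoate | COC(=O)CCNC(=O)c1ccc[nH]1 | intermediate |
| 4 | 3-(1H-pyrrole-2-carboxamido)propanoic acid | OC(=O)CCNC(=O)c1ccc[nH]1 | intermediate |
| 5 | 1,5,6,7-tetrahydropyrrolo[2,3-c]azepine-4,8-dione | O=C1CCNC(=O)c2[nH]ccc21 | intermediate |
| 6 | 2,3-dibromo-1,5,6,7-tetrahydropyrrolo[2,3-c]azepine-4,8-dione | O=C1CCNC(=O)c2[nH]c(Br)c(Br)c21 | intermediate |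
| 7 | ethynylmagnesium bromide | C#C[Mg]Br | starting material (reagent) |
| 8 | 2,3-dibromo-4-ethynyl-4-hydroxy-1,5,6,7-tetrahydropyrrolo[2,3-c]azepin-8-one (racemic) | C#CC1(O)CCNC(=O)c2[nH]c(Br)c(Br)c21 | intermediate |
| 9 | 4-acetyl-2,3-dibromo-1,6-dihydropyrrolo[2,3-c]azepin-8(7H)-one | CC(=O)C1=CCNC(=O)c2[nH]c(Br)c(Br)c21 | intermediate |
| 10 | 4-(bromoacetyl)-2,3-dibromo-1,6-dihydropyrrolo[2,3-c]azepin-8(7H)-one | BrCC(=O)C1=CCNC(=O)c2[nH]c(Br)c(Br)c21 | intermediate |
| 11 | N-acetylguanidine | CC(=O)NC(N)=N | starting material (reagent) |
| 12 | 2-acetamido-imidazolyl azepinone (N-acetyl stevensine) | CC(=O)Nc1ncc(C2=CCNC(=O)c3[nH]c(Br)c(Br)c32)[nH]1 | intermediate |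
| 13 | stevensine (achiral) | Nc1ncc(C2=CCNC(=O)c3[nH]c(Br)c(Br)c32)[nH]1 | target |

## Totals
Total step count: 9. Longest linear sequence: 9 steps (1 → 3 → 4 → 5 → 6 → 8 → 9 → 10 → 12 → 13).

## Three steps most likely to fail
1. **Step 3 (PPA Friedel–Crafts cyclization):** the free pyrrole can oligomerize or acylate intermolecularly at C5, giving a low yield.
   Fallback: build the C3–C(=O) bond intermolecularly. Take N-SEM-3-iodopyrrole-2-carboxylate, do an i-PrMgCl·LiCl exchange, and add the Weinreb amide of N-Boc-β-alanine. Then remove the Boc group and lactamize the amine onto the ester.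
2. **Step 5 (ethynyl addition):** the 3-acylpyrrole ketone is a vinylogous amide, and it is further deactivated once the pyrrole NH is deprotonated.
   Fallback: skip steps 5 and 6. Convert **6** to the enol triflate (KHMDS, PhNTf2) and couple it with tributyl(1-ethoxyvinyl)stannane under Pd catalysis. Hydrolysis of the enol ether then gives **9** directly.
3. **Step 6 (Rupe rearrangement):** the cation next to the electron-poor dibromopyrrole is disfavoured, and the Meyer–Schuster enal or decomposition may compete.
   Fallback: dehydrate **8** with Burgess reagent to the isolated enyne, then hydrate the alkyne under Au(I)/H2O catalysis to give **9**.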